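Atom numbers follow the prostanoid convention (C1 = ester carbon, ring = C8–C12, O7/O9/O12 = oxygens on C7/C9/C12). The acetate goes on O7 last. The 7-hydroxy compound is cut at C6–C7 into a (Z)-alkenylboronic acid (C1–C6, from methyl hex-5-ynoate) and the core (C7–C20) at the enol level of its β-keto aldehyde, the C8-hydroxymethylene ketone.
Enabling feature: O7–C7–C8–C12–O12 is a 1,3-dioxygen array whose C7 arm and O12 lie on the same face of the ring C8–C12. In the hydroxymethylene ketone, C7 is the β-carbon of an exocyclic enone C7=C8–C9=O9 that this ring locks s-cis. One boron atom can therefore bridge O7 and O12 in a temporary six-membered 1,3,2-dioxaborinine ring and hand its alkenyl group to C7.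
The temporary ring carries the fragment, sets C7 (delivery on the O12 face) and C8 (cis-fused protonation) from C12 alone, and is hydrolysed in the work-up.
Core: C7 comes from Claisen formylation at C8, and C10–Br from nucleophilic epoxidation, bromide opening and elimination. C12 comes from α-selective (Z)-octenylbarium addition to (R)-4-silyloxycyclopentenone, whose C9 stereocentre relays the chirality and is then oxidised away.
Ring order: the carbocycle C8–C12 comes with the starting enone; an oxirane (C10–C11) and the boron ring are the only rings made, and both are temporary.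

Key step: step 10

Remark on the chemistry: the hydroxymethylene ketones are tautomer mixtures and are drawn as the hydrogen-bonded Z-enols. The epoxy ketone is drawn as the isomer anti to the silyloxy group, and either epoxide gives the same bromoenone.

Step 1
Reactants: 1 (2Z)-oct-2-en-1-ol
Product: 2 (2Z)-1-chlorooct-2-ene
Conditions: NCS, Me2S, CH2Cl2, −20 to 0 °C
Reagents that add atoms: N-chlorosuccinimide, O=C1CCC(=O)N1Cl
Why: Corey–Kim-type chlorination: the alkoxysulfonium salt from NCS·SMe2 is displaced by chloride in an SN2 reaction at the primary carbon, so neither allylic transposition nor loss of the Z geometry is expected.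

Step 2
Reactants: 2 (2Z)-1-chlorooct-2-ene; 3 (4R)-4-[(tert-butyldimethylsilyl)oxy]cyclopent-2-en-1-one
Product: 5 (1S,4R)-4-[(tert-butyldimethylsilyl)oxy]-1-[(2Z)-oct-2-en-1-yl]cyclopent-2-en-1-ol, via (2Z)-oct-2-enylbarium chloride 4 (not isolated)
Conditions: Li, biphenyl, BaI2, THF, rt; 2, −78 °C; then 3, −78 °C; H2O
Reagents that add atoms: none
Why: Allylbarium addition to a ketone: allylic barium reagents formed at −78 °C keep their Z geometry and react 1,2 through the unsubstituted α-carbon, and attack on C12=O anti to the C9 silyloxy group should set C12 with the octenyl chain trans and the new hydroxyl cis to O9.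

Step 3
Reactants: 5 (1S,4R)-4-[(tert-butyldimethylsilyl)oxy]-1-[(2Z)-oct-2-en-1-yl]cyclopent-2-en-1-ol
Product: 6 (1S,4R)-1-[(2Z)-oct-2-en-1-yl]cyclopent-2-ene-1,4-diol
Conditions: Bu4NF, THF, 0 °C to rt
Reagents that add atoms: none
Why: Fluoride-induced cleavage of the silyl ether (Si–F bond formation) leaves both alkenes and both stereocentres untouched.

Step 4
Reactants: 6 (1S,4R)-1-[(2Z)-oct-2-en-1-yl]cyclopent-2-ene-1,4-diol
Product: 7 (4S)-4-hydroxy-4-[(2Z)-oct-2-en-1-yl]cyclopent-2-en-1-one
Conditions: MnO2, CH2Cl2, rt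
Reagents that add atoms: none
Why: Allylic oxidation with MnO2 can only take the secondary allylic alcohol at C9 to the enone, the tertiary C12 carbinol being inert, so the relay stereocentre C9 is erased and C12 stays.

Step 5
Reactants: 7 (4S)-4-hydroxy-4-[(2Z)-oct-2-en-1-yl]cyclopent-2-en-1-one
Product: 8 (4S)-4-[(2Z)-oct-2-en-1-yl]-4-[(triethylsilyl)oxy]cyclopent-2-en-1-one
Conditions: Et3SiOTf, 2,6-lutidine, CH2Cl2, −78 to 0 °C
Reagents that add atoms: triethylsilyl triflate, CC[Si](CC)(CC)OS(=O)(=O)C(F)(F)F
Why: Silyl triflate silylation of a tertiary alcohol; with O12 capped no C12 alkoxide can start a retro-aldol opening of the C8–C12 bond, so C12 cannot racemise in the basic steps 6 to 8.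

Step 6
Reactants: 8 (4S)-4-[(2Z)-oct-2-en-1-yl]-4-[(triethylsilyl)oxy]cyclopent-2-en-1-one
Product: 9 (1R,4S,5S)-4-[(2Z)-oct-2-en-1-yl]-4-[(triethylsilyl)oxy]-6-oxabicyclo[3.1.0]hexan-2-one
Conditions: t-BuOOH, DBU, CH2Cl2, 0 °C to rt
Reagents that add atoms: tert-butyl hydroperoxide, CC(C)(C)OO
Why: Weitz–Scheffer nucleophilic epoxidation attacks only the electron-poor C10=C11 bond and leaves the isolated Z alkene alone; attack anti to the silyloxy group is expected, and both new stereocentres are erased in step 7.

Step 7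
Reactants: 9 (1R,4S,5S)-4-[(2Z)-oct-2-en-1-yl]-4-[(triethylsilyl)oxy]-6-oxabicyclo[3.1.0]hexan-2-one
Product: 11 (4S)-2-bromo-4-[(2Z)-oct-2-en-1-yl]-4-[(triethylsilyl)oxy]cyclopent-2-en-1-one, via bromohydrin trimethylsilyl ether 10 (not isolated)
Conditions: Me3SiBr, CH2Cl2, −40 °C; then DBU, −20 to 0 °C
Reagents that add atoms: bromotrimethylsilane, C[Si](C)(C)Br
Why: Silyl-activated opening of the α,β-epoxy ketone by bromide at C10 (SN2 next to the carbonyl, C11 being neopentyl) and E1cB loss of trimethylsilanolate is the standard epoxy ketone to α-halo enone sequence and never exposes the side-chain alkene to electrophilic bromine.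

Step 8
Reactants: 11 (4S)-2-bromo-4-[(2Z)-oct-2-en-1-yl]-4-[(triethylsilyl)oxy]cyclopent-2-en-1-one
Product: 13 (4R,5Z)-2-bromo-4-hydroxy-5-(hydroxymethylidene)-4-[(2Z)-oct-2-en-1-yl]cyclopent-2-en-1-one, via triethylsilyl-protected hydroxymethylene ketone 12 (not isolated)
Conditions: LiN(SiMe3)2, THF, −78 °C; HCO2CH2CF3, −78 °C; AcOH; then HF·pyridine, THF, 0 °C
Reagents that add atoms: 2,2,2-trifluoroethyl formate, O=COCC(F)(F)F
Why: Crossed Claisen formylation of the only possible enolate (C8, the α′ position) with an activated formate, followed by HF cleavage of the triethylsilyl ether under acidic conditions that leave the enol, the vinyl bromide and C12 untouched.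

Step 9
Reactants: 14 methyl hex-5-ynoate
Product: 16 [(1Z)-6-methoxy-6-oxohex-1-en-1-yl]boronic acid, via catechol alkenylboronate 15 (not isolated)
Conditions: catecholborane, [Rh(cod)Cl]2 (cat.), P(i-Pr)3, Et3N, cyclohexane, rt; then H2O
Reagents that add atoms: catecholborane, B1Oc2ccccc2O1; water, O
Why: Rhodium-catalysed formal trans-hydroboration of a terminal alkyne (through a rhodium vinylidene) gives the (Z)-1-alkenylboronate, the ester is tolerated, and water cleaves the catechol ester.

Step 10
Reactants: 13 (4R,5Z)-2-bromo-4-hydroxy-5-(hydroxymethylidene)-4-[(2Z)-oct-2-en-1-yl]cyclopent-2-en-1-one; 16 [(1Z)-6-methoxy-6-oxohex-1-en-1-yl]boronic acid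
Product: 19 methyl (5Z,7S)-7-[(1R,5S)-3-bromo-5-hydroxy-5-[(2Z)-oct-2-en-1-yl]-2-oxocyclopent-3-en-1-yl]-7-hydroxyhept-5-enoate, via cyclic alkenylboronate 17 (not isolated), via cyclic borate 18 (not isolated)
Conditions: 4 Å MS, CH2Cl2, rt; then (CF3)2CHOH, DABCO (cat.), −20 °C to rt; pH 7 buffer
Reagents that add atoms: none
Why: Proposed new method: the acidic enol O7–H and the tertiary O12–H of 13 condense with 16 to the six-membered 1,3,2-dioxaborinine 17 (ring B–O7–C7=C8–C12–O12, closed by two reversible B–O condensations that only the E-enol tautomer can complete, so the tautomer mixture is funnelled into it), which holds O7 on the C12 side of C7=C8 and places boron under the ring plane on the O12 face within bonding reach of C7. DABCO (or hexafluoroisopropoxide) makes boron tetrahedral, the axial (Z)-alkenyl group moves with its bonding pair from boron to C7 of the hydrogen-bond-activated enone C7=C8–C9=O9 through the six-membered array B–O12–C12–C8–C7···C6, and (CF3)2CHOH protonates the resulting C9 enolate at C8 and caps boron to give 18, which the buffer hydrolyses. The closest known reaction types are the hydroxyl-directed Michael addition of alkenylboronic acids to γ-hydroxy enones, the Petasis transfer of an alkenyl group from a hydroxyl-bound boronate and the 1,4-addition of alkenylboron reagents to s-cis enones, all of which keep the alkene geometry. C7 should become S because the alkenyl group can only arrive on the O12 face while O7 is held toward C12, and C8 should become R because protonation has to give the cis-fused 6/5 bicycle (a trans fusion on the flat cyclopentenone is out of reach), which is also the thermodynamically preferred trans arrangement of the two carbon chains. The step needs C7 to react and not the second acceptor carbon C11, which the second B–O bond secures by aiming boron away from C11 (itself s-trans, neopentyl and α-brominated), and no metal that could insert into C10–Br is present. Loss of O7 by E1cB is held back because O7 is a tethered borate oxygen whose C7–O7 bond is kept by the ring near the nodal plane of the enolate.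

Step 11
Reactants: 19 methyl (5Z,7S)-7-[(1R,5S)-3-bromo-5-hydroxy-5-[(2Z)-oct-2-en-1-yl]-2-oxocyclopent-3-en-1-yl]-7-hydroxyhept-5-enoate
Product: 20 methyl (5Z,7S)-7-acetoxy-7-[(1R,5S)-3-bromo-5-hydroxy-5-[(2Z)-oct-2-en-1-yl]-2-oxocyclopent-3-en-1-yl]hept-5-enoate (the target)
Conditions: Ac2O, pyridine, CH2Cl2, 0 °C
Reagents that add atoms: acetic anhydride, CC(=O)OC(C)=O
Why: Chemoselective acylation: without DMAP only the secondary allylic O7–H reacts while the tertiary O12–H stays free, and the weak base at low temperature should keep the β-acetoxy ketone from E1cB elimination and C8 from epimerising.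

Compound list
1 | (2Z)-oct-2-en-1-ol | CCCCC/C=C\CO | starting material
2 | (2Z)-1-chlorooct-2-ene | CCCCC/C=C\CCl | intermediate
3 | (4R)-4-[(tert-butyldimethylsilyl)oxy]cyclopent-2-en-1-one | O=C1C=C[C@H](O[Si](C)(C)C(C)(C)C)C1 | starting material
4 | (2Z)-oct-2-enylbarium chloride | CCCCC/C=C\C[Ba]Cl | intermediate
5 | (1S,4R)-4-[(tert-butyldimethylsilyl)oxy]-1-[(2Z)-oct-2-en-1-yl]cyclopent-2-en-1-ol | CCCCC/C=C\C[C@@]1(O)C=C[C@H](O[Si](C)(C)C(C)(C)C)C1 | intermediate
6 | (1S,4R)-1-[(2Z)-oct-2-en-1-yl]cyclopent-2-ene-1,4-diol | CCCCC/C=C\C[C@@]1(O)C=C[C@H](O)C1 | intermediate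
7 | (4S)-4-hydroxy-4-[(2Z)-oct-2-en-1-yl]cyclopent-2-en-1-one | CCCCC/C=C\C[C@@]1(O)C=CC(=O)C1 | intermediate
8 | (4S)-4-[(2Z)-oct-2-en-1-yl]-4-[(triethylsilyl)oxy]cyclopent-2-en-1-one | CCCCC/C=C\C[C@@]1(O[Si](CC)(CC)CC)C=CC(=O)C1 | intermediate
9 | (1R,4S,5S)-4-[(2Z)-oct-2-en-1-yl]-4-[(triethylsilyl)oxy]-6-oxabicyclo[3.1.0]hexan-2-one | CCCCC/C=C\C[C@@]1(O[Si](CC)(CC)CC)[C@H]2O[C@H]2C(=O)C1 | intermediate
10 | (2S,3R,4S)-2-bromo-4-[(2Z)-oct-2-en-1-yl]-4-[(triethylsilyl)oxy]-3-[(trimethylsilyl)oxy]cyclopentan-1-one | CCCCC/C=C\C[C@@]1(O[Si](CC)(CC)CC)[C@@H](O[Si](C)(C)C)[C@H](Br)C(=O)C1 | intermediate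
11 | (4S)-2-bromo-4-[(2Z)-oct-2-en-1-yl]-4-[(triethylsilyl)oxy]cyclopent-2-en-1-one | CCCCC/C=C\C[C@@]1(O[Si](CC)(CC)CC)C=C(Br)C(=O)C1 | intermediate
12 | (4R,5Z)-2-bromo-5-(hydroxymethylidene)-4-[(2Z)-oct-2-en-1-yl]-4-[(triethylsilyl)oxy]cyclopent-2-en-1-one | CCCCC/C=C\C[C@@]1(O[Si](CC)(CC)CC)C=C(Br)C(=O)/C1=C\O | intermediate
13 | (4R,5Z)-2-bromo-4-hydroxy-5-(hydroxymethylidene)-4-[(2Z)-oct-2-en-1-yl]cyclopent-2-en-1-one | CCCCC/C=C\C[C@@]1(O)C=C(Br)C(=O)/C1=C\O | intermediate
14 | methyl hex-5-ynoate | C#CCCCC(=O)OC | starting material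
15 | methyl (5Z)-6-(1,3,2-benzodioxaborol-2-yl)hex-5-enoate | COC(=O)CCC/C=C\B1Oc2ccccc2O1 | intermediate
16 | [(1Z)-6-methoxy-6-oxohex-1-en-1-yl]boronic acid | COC(=O)CCC/C=C\B(O)O | intermediate
17 | cyclic (Z)-alkenylboronate of 13: boron bridges O7 and O12 in a 1,3,2-dioxaborinine fused at C8–C12, C7=C8 E, C12 as in 13 | CCCCC/C=C\C[C@]12OB(/C=C\CCCC(=O)OC)O/C=C1/C(=O)C(Br)=C2 | intermediate
18 | cyclic hexafluoroisopropyl borate of 19: boron bridges O7 and O12, cis-fused, 7S,8R,12S | CCCCC/C=C\C[C@]12OB(OC(C(F)(F)F)C(F)(F)F)O[C@@H](/C=C\CCCC(=O)OC)[C@H]1C(=O)C(Br)=C2 | intermediate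
19 | methyl (5Z,7S)-7-[(1R,5S)-3-bromo-5-hydroxy-5-[(2Z)-oct-2-en-1-yl]-2-oxocyclopent-3-en-1-yl]-7-hydroxyhept-5-enoate | CCCCC/C=C\C[C@@]1(O)C=C(Br)C(=O)[C@@H]1[C@H](/C=C\CCCC(=O)OC)O | intermediate
20 | methyl (5Z,7S)-7-acetoxy-7-[(1R,5S)-3-bromo-5-hydroxy-5-[(2Z)-oct-2-en-1-yl]-2-oxocyclopent-3-en-1-yl]hept-5-enoate | CCCCC/C=C\C[C@@]1(O)C=C(Br)C(=O)[C@@H]1[C@H](/C=C\CCCC(=O)OC)OC(C)=O | target

Total step count: 11
Longest linear sequence: 10 steps (1 → 2 → 5 → 6 → 7 → 8 → 9 → 11 → 13 → 19 → 20)

Steps most likely to fail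

Step 10 (Proposed new method).
- Risk: the alkenyl shift from the tetracoordinate boronate may be too slow. Protodeboronation, parking of boron in the unreactive O7/O9 chelate mode, or E1cB loss of O7 after the transfer could then take over.
- Fallback (known chemistry, from 13 and 16 back to 19): the temporary ring is built from carbon and isolated, and the alkenyl group is brought in from outside by a metal catalyst. 13 is treated with 2-methoxypropene and PPTS (CH2Cl2, 0 °C) to give the O7,O12-isopropylidene acetal F1, a cyclic β-alkoxy enone. A Hayashi–Miyaura 1,4-addition of 16 ([Rh(cod)OH]2, BINAP of the matched hand, dioxane/H2O, rt) is a reaction type known for alkenylboronic acids and for cyclic β-alkoxy enones. Monovalent rhodium should leave C10–Br alone in it. It should place the alkenyl group on C7 under ligand control, while the acetal ring again forces the cis-fused protonation at C8, giving the 7,12-O-isopropylidene derivative F2. 80% aqueous AcOH at rt then frees 19.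

Step 2.
- Risk: loss of α-selectivity or of the Z geometry in the barium reagent, poor facial selectivity at C12=O, or enolisation of the silyloxy enone by the basic reagent.
- Fallback (from 3 back to 5): the chain is built in pieces from a symmetric allyl nucleophile. Allylmagnesium bromide with CeCl3 (THF, −78 °C) adds to 3 anti to the silyloxy group to give the allyl carbinol F3. A Johnson–Lemieux cleavage (OsO4 cat., NaIO4, 2,6-lutidine, dioxane/H2O) of the terminal alkene, which is faster than attack on the flanked ring alkene, gives the β-hydroxy aldehyde F4. A salt-free Wittig reaction (n-hexyltriphenylphosphonium bromide, NaN(SiMe3)2, THF, −78 °C) closes the Z alkene and returns 5.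

Step 11.
- Risk: base-induced E1cB loss of the newly formed acetate during the acylation, or epimerisation at C8.
- Fallback (from 19 back to 20): the acetate carbon is brought in under acid only. 19 is condensed with MeC(OMe)3 and PPTS (CH2Cl2, rt) to the cyclic O7,O12-orthoacetate F5. Brief treatment with aqueous AcOH at 0 °C opens the orthoester, the hindered tertiary O12 being released and the acetyl group staying on the secondary O7, which gives 20.

Further compounds
F1 | step 10 | O7,O12-isopropylidene acetal of 13 (2,2-dimethyl-4H-1,3-dioxin fused at C8–C12, C7=C8 E) | CCCCC/C=C\C[C@]12OC(C)(C)O/C=C1/C(=O)C(Br)=C2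
F2 | step 10 | 7,12-O-isopropylidene derivative of 19 (cis-fused 1,3-dioxane, 7S,8R,12S) | CCCCC/C=C\C[C@]12OC(C)(C)O[C@@H](/C=C\CCCC(=O)OC)[C@H]1C(=O)C(Br)=C2
F3 | step 2 | (1S,4R)-4-[(tert-butyldimethylsilyl)oxy]-1-(prop-2-en-1-yl)cyclopent-2-en-1-ol | C=CC[C@@]1(O)C=C[C@H](O[Si](C)(C)C(C)(C)C)C1
F4 | step 2 | 2-[(1R,4R)-4-[(tert-butyldimethylsilyl)oxy]-1-hydroxycyclopent-2-en-1-yl]acetaldehyde | O=CC[C@@]1(O)C=C[C@H](O[Si](C)(C)C(C)(C)C)C1
F5 | step 11 | cyclic O7,O12-orthoacetate of 19 (2-methoxy-2-methyl-1,3-dioxane, both epimers at the orthoester carbon) | CCCCC/C=C\C[C@]12OC(C)(OC)O[C@@H](/C=C\CCCC(=O)OC)[C@H]1C(=O)C(Br)=C2
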